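**Retrosynthetic overview**
1. Target ⇒ C1 angeloylation and C7 oxidation of mono-ester 27 ⇒ Evans–Tishchenko union of tricyclic β-hydroxy ketone 23 with epoxy aldehyde 26 (trans-1,3-diol, the two oxygens differentiated).
2. 23 ⇒ ligand-controlled β-borylation of enone 21; seven-membered ring (last ring) ⇒ aldol condensation of a 1,3-diaxial acetyl/aldehyde pair on bicycle 18 (acetyl from the alkyne).
3. C5 arm ⇒ Horner–Wadsworth–Emmons reaction on cyclobutanone 12, face-selective conjugate reduction, gem-dimethylation, nitrile → aldehyde.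
4. Key step: cyclobutane and six-membered ring together ⇒ intramolecular vinylketene–enyne [2+2] of acyclic acid 9; its silyloxy stereocentre (the later C7 carbonyl) relays the absolute configuration.
5. 9 ⇒ catalytic asymmetric vinylogous Mukaiyama aldol of enynal 2 with dienolate 5. Ring order: four + six (one step), then seven.

Assumption: compounds 1, 3, 24 and 28 are taken as purchasable; core carbons are called C1–C11 in the order of the target SMILES (C1 CH–O-angelate, C2 CH2, C3 CH–O-epoxy ester, C4 CMe2, C5/C6/C10/C11 cyclobutane, C7 C=O, C8, C9 C–Me), and the same labels are used for these carbons in earlier intermediates.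

**Step 1**
Reactants: 1 (E)-3-methylpent-2-en-4-yn-1-ol
Product: 2 (E)-3-methylpent-2-en-4-ynal
Conditions: MnO2 (15 equiv), CH2Cl2, rt; filtered and used as a solution
Reagents that add atoms: none
Why: Allylic alcohol oxidation with activated MnO2 stops at the conjugated enynal and leaves the E alkene and the alkyne untouched.

**Step 2**
Reactants: 3 tert-butyl 3-methylbut-2-enoate
Product: 5 tert-butyl[(1-tert-butoxy-3-methylbuta-1,3-dien-1-yl)oxy]dimethylsilane, via lithium dienolate 4 (not isolated)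
Conditions: LiN(i-Pr)2, THF, −78 °C; then TBSCl, DMPU, −78 °C → rt
Reagents that add atoms: tert-butyldimethylsilyl chloride, CC(C)(C)[Si](C)(C)Cl
Why: Kinetic γ-deprotonation of the senecioate and O-silylation of the dienolate give the silyl dienol ether (silyl ketene acetal formation).

**Step 3**
Reactants: 2 (E)-3-methylpent-2-en-4-ynal; 5 silyl dienol ether
Product: 7 tert-butyl (2E,5S,6E)-5-hydroxy-3,7-dimethylnona-2,6-dien-8-ynoate, via trichlorosilyl ether 6 (not isolated)
Conditions: SiCl4 (1.1 equiv), Denmark's (S,S)-bisphosphoramide (from N,N'-dimethyl-1,1'-binaphthyl-2,2'-diamine, pentane-1,5-diyl linker; 2 mol %), i-Pr2NEt (10 mol %), CH2Cl2, −78 °C; then aq. KF/NaHCO3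
Reagents that add atoms: none
Why: Lewis-base-catalysed, SiCl4-mediated vinylogous Mukaiyama aldol addition in which the dienolate reacts at its γ-carbon and the chiral phosphoramide-bound silicon cation directs it to the Si face of the aldehyde (the catalyst antipode for this sense, (S,S) by the usual model), setting 5S (the later C7) and the 2E enoate.

**Step 4**
Reactants: 7 hydroxy tert-butyl ester
Product: 9 (2E,5S,6E)-5-[(tert-butyldimethylsilyl)oxy]-3,7-dimethylnona-2,6-dien-8-ynoic acid, via bis-silyl compound 8 (not isolated)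
Conditions: TBSOTf (2.5 equiv), 2,6-lutidine, CH2Cl2, 0 °C → rt; then K2CO3, MeOH/H2O, rt; work-up at pH 4
Reagents that add atoms: tert-butyldimethylsilyl triflate, CC(C)(C)[Si](C)(C)OS(=O)(=O)C(F)(F)F
Why: TBSOTf silylates the carbinol and turns the tert-butyl ester into a silyl ester with loss of isobutene, and mild methanolysis then frees the acid while the secondary TBS ether stays (protecting-group exchange).

**Step 5 (key step)**
Reactants: 9 silyloxy dienynoic acid
Product: 12 (1R,2S,5R,7R)-2-[(tert-butyldimethylsilyl)oxy]-7-ethynyl-7-methyl-4-methylidenebicyclo[3.1.1]heptan-6-one, via acid chloride 10 (not isolated), via vinylketene 11 (not isolated)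
Conditions: Me2C=C(Cl)NMe2 (1.1 equiv), CH2Cl2, 0 °C; then added over 6 h to Et3N (5 equiv), PhMe, 110 °C (0.01 M)
Reagents that add atoms: none
Why: Snider-type intramolecular vinylketene–alkene [2+2] cycloaddition in the bridged mode, in which the ketene carbonyl carbon bonds to the less substituted alkene carbon and the α-carbon to the methyl/ethynyl-bearing carbon so that cyclobutanone and six-membered ring form together; the E alkene places ethynyl anti and methyl syn to the three-carbon bridge, and A(1,3) strain (carbinol H eclipsing the alkene, OTBS away from the ketene) lets the 5S centre fix C6, C10 and C11 in the target's absolute sense.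

**Step 6**
Reactants: 12 bicyclic cyclobutanone
Product: 13 2-[2-[(tert-butyldimethylsilyl)oxy]-7-ethynyl-7-methyl-4-methylidenebicyclo[3.1.1]heptan-6-ylidene]acetonitrile (ring centres as in 12; E/Z mixture)
Conditions: (EtO)2P(O)CH2CN, NaH, THF, 0 → 60 °C
Reagents that add atoms: diethyl (cyanomethyl)phosphonate, CCOP(=O)(CC#N)OCC
Why: Horner–Wadsworth–Emmons olefination of the strained, non-enolisable cyclobutanone with a small phosphonate anion; the geometry of the new alkene is irrelevant.

**Step 7**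
Reactants: 13 alkylidene nitrile
Product: 14 2-[2-[(tert-butyldimethylsilyl)oxy]-7-ethynyl-7-methyl-4-methylidenebicyclo[3.1.1]heptan-6-yl]acetonitrile (new 6-H syn to the C2–C4 bridge; CH2CN cis to ethynyl)
Conditions: Mg turnings (15 equiv), MeOH, 0 °C → rt
Reagents that add atoms: none
Why: Single-electron conjugate reduction of the unsaturated nitrile (Mg/MeOH) in which the face of C5 toward C11 is blocked by the axial ethynyl group, so hydrogen enters from the side of the three-carbon bridge and the cyanomethyl arm ends cis to ethynyl, as the seven-membered ring will require.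

**Step 8**
Reactants: 14 nitrile
Product: 16 2-[2-[(tert-butyldimethylsilyl)oxy]-7-ethynyl-7-methyl-4-methylidenebicyclo[3.1.1]heptan-6-yl]-2-methylpropanenitrile, via monomethyl nitrile 15 (not isolated)
Conditions: LiN(i-Pr)2 (2.2 equiv), THF, −78 °C, MeI (1.0 equiv); then LiN(i-Pr)2 (1.2 equiv), MeI (1.1 equiv), −78 °C
Reagents that add atoms: iodomethane, CI
Why: Double α-alkylation of the nitrile anion builds the C4 quaternary carbon, the more basic nitrile carbanion of the acetylide/nitrile dianion reacting with MeI while the lithium acetylide is inert at −78 °C.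

**Step 9**
Reactants: 16 tertiary nitrile
Product: 18 2-[2-[(tert-butyldimethylsilyl)oxy]-7-ethynyl-7-methyl-4-methylidenebicyclo[3.1.1]heptan-6-yl]-2-methylpropanal, via aldimine 17 (not isolated)
Conditions: i-Bu2AlH (2.5 equiv), PhMe, −78 °C; then aq. Rochelle salt, wet SiO2
Reagents that add atoms: water, O
Why: Partial reduction of a hindered tertiary nitrile, one hydride adding to give the aluminium imine that hydrolyses to the neopentyl aldehyde.

**Step 10**
Reactants: 18 alkynyl aldehyde
Product: 21 tricyclic enone (C1 ketone, C2=C3, C4 gem-dimethyl, 7S OTBS, C9 methylidene; C5, C6, C10, C11 as in the target), via keto aldehyde 19 (not isolated), via aldol 20 (not isolated)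
Conditions: Ph3PAuCl (2 mol %), AgOTf (2 mol %), dioxane/H2O (10:1), 60 °C; then KOH (0.2 equiv), MeOH, 50 °C
Reagents that add atoms: water, O
Why: Gold-catalysed Markovnikov hydration of the terminal alkyne gives the methyl ketone, whose only enolisable position condenses with the non-enolisable aldehyde held 1,3-diaxial to it (intramolecular aldol condensation) to close the seven-membered ring.

**Step 11**
Reactants: 21 tricyclic enone
Product: 23 tricyclic β-hydroxy ketone (3R OH, C1 ketone; otherwise as 21), via pinacol boronate 22 (not isolated)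
Conditions: B2pin2 (1.1 equiv), CuCl (5 mol %), NaOt-Bu (10 mol %), QuinoxP* (6 mol %, enantiomer for Re-face attack at C3), MeOH (2 equiv), THF, rt; then NaBO3·4H2O, THF/H2O, rt
Reagents that add atoms: sodium perborate tetrahydrate, [Na+].[Na+].O[B-]1(O)OO[B-](O)(O)OO1
Why: Copper-catalysed asymmetric conjugate borylation of the cyclic enone followed by stereoretentive C–B oxidation; the two enone faces differ only remotely, so the ligand, not the substrate, sets the 3R carbinol.

**Step 12**
Reactants: 24 (E)-2-methylbut-2-en-1-ol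
Product: 25 (2R,3R)-2,3-epoxy-2-methylbutan-1-ol
Conditions: Ti(Oi-Pr)4 (10 mol %), D-(−)-diisopropyl tartrate (12 mol %), t-BuOOH, 4 Å MS, CH2Cl2, −20 °C
Reagents that add atoms: tert-butyl hydroperoxide, CC(C)(C)OO
Why: Sharpless asymmetric epoxidation, the D-(−)-tartrate delivering oxygen to the face of the E allylic alcohol that gives the 2R,3R epoxy alcohol.

**Step 13**
Reactants: 25 epoxy alcohol
Product: 26 (2S,3R)-2,3-dimethyloxirane-2-carbaldehyde
Conditions: TEMPO (10 mol %), PhI(OAc)2 (1.1 equiv), CH2Cl2, rt; used as a solution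
Reagents that add atoms: none
Why: Oxoammonium (TEMPO) oxidation of the primary alcohol to the non-enolisable epoxy aldehyde without touching the epoxide or its two stereocentres.

**Step 14**
Reactants: 23 tricyclic β-hydroxy ketone; 26 epoxy aldehyde
Product: 27 tricyclic hydroxy ester (1R OH free, 3R O-(2S,3R)-2,3-dimethyloxirane-2-carbonyl, 7S OTBS, C9 methylidene)
Conditions: SmI2 (30 mol %) pre-reacted with PhCHO (30 mol %), THF, rt; then the hydroxy ketone and the epoxy aldehyde (fourfold excess), THF, −10 °C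
Reagents that add atoms: none
Why: Evans–Tishchenko reaction in which the samarium-bound hemiacetal formed from the C3 hydroxyl and the aldehyde transfers its hydride intramolecularly to the C1 ketone from the face of the C3 oxygen, giving the trans (anti) 1,3-diol with the epoxy acyl group on O3 and the new 1R carbinol free, every atom of both partners ending in the product; pre-forming the catalyst from SmI2 and PhCHO keeps divalent samarium away from the epoxy aldehyde.

**Step 15**
Reactants: 27 hydroxy ester; 28 angelic acid ((Z)-2-methylbut-2-enoic acid)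
Product: 29 tricyclic diester (C1 angelate, C3 epoxy ester, 7S OTBS, C9 methylidene)
Conditions: 28, 2,4,6-trichlorobenzoyl chloride, Et3N, PhMe, rt; then 27, PhMe, 80 °C
Reagents that add atoms: none
Why: Yamaguchi-type acylation through the preformed angelic 2,4,6-trichlorobenzoic mixed anhydride without a nucleophilic catalyst, which esterifies the hindered alcohol without Z-to-E isomerisation.

**Step 16**
Reactants: 29 silyl ether diester
Product: 30 tricyclic diester alcohol (7S OH)
Conditions: HF·pyridine, pyridine, THF, 0 °C → rt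
Reagents that add atoms: none
Why: Buffered fluoride desilylation of the secondary TBS ether, which leaves both esters and the epoxide intact.

**Step 17**
Reactants: 30 diester alcohol
Product: 32 CNP0149458.1 (1R,3R,5S,6R,10R,11R; C1 angelate, C3 (2S,3R)-2,3-dimethyloxirane-2-carboxylate, C7 ketone, C8=C9), via exo-methylene ketone 31 (not isolated)
Conditions: Dess–Martin periodinane, NaHCO3, CH2Cl2, 0 °C → rt; then DBU (0.2 equiv), 0 °C
Reagents that add atoms: none
Why: Dess–Martin oxidation gives the β,γ-unsaturated ketone and base-mediated isomerisation moves the exocyclic alkene into conjugation (verbenone-type enone), with no stereocentre touched.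

**Compound list**
1 | (E)-3-methylpent-2-en-4-yn-1-ol | OC/C=C(\C)C#C | starting material
2 | (E)-3-methylpent-2-en-4-ynal | O=C/C=C(\C)C#C | intermediate
3 | tert-butyl 3-methylbut-2-enoate | CC(C)=CC(=O)OC(C)(C)C | starting material
4 | lithium 1-tert-butoxy-3-methylbuta-1,3-dien-1-olate | C=C(C)C=C([O-])OC(C)(C)C.[Li+] | intermediate
5 | tert-butyl[(1-tert-butoxy-3-methylbuta-1,3-dien-1-yl)oxy]dimethylsilane | C=C(C)C=C(OC(C)(C)C)O[Si](C)(C)C(C)(C)C | intermediate
6 | tert-butyl (2E,5S,6E)-3,7-dimethyl-5-(trichlorosilyloxy)nona-2,6-dien-8-ynoate | CC(C)(C)OC(=O)/C=C(\C)C[C@H](O[Si](Cl)(Cl)Cl)/C=C(\C)C#C | intermediate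
7 | tert-butyl (2E,5S,6E)-5-hydroxy-3,7-dimethylnona-2,6-dien-8-ynoate | CC(C)(C)OC(=O)/C=C(\C)C[C@H](O)/C=C(\C)C#C | intermediate
8 | tert-butyldimethylsilyl (2E,5S,6E)-5-[(tert-butyldimethylsilyl)oxy]-3,7-dimethylnona-2,6-dien-8-ynoate | CC(C)(C)[Si](C)(C)OC(=O)/C=C(\C)C[C@H](O[Si](C)(C)C(C)(C)C)/C=C(\C)C#C | intermediate
9 | (2E,5S,6E)-5-[(tert-butyldimethylsilyl)oxy]-3,7-dimethylnona-2,6-dien-8-ynoic acid | OC(=O)/C=C(\C)C[C@H](O[Si](C)(C)C(C)(C)C)/C=C(\C)C#C | intermediate
10 | (2E,5S,6E)-5-[(tert-butyldimethylsilyl)oxy]-3,7-dimethylnona-2,6-dien-8-ynoyl chloride | ClC(=O)/C=C(\C)C[C@H](O[Si](C)(C)C(C)(C)C)/C=C(\C)C#C | intermediate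
11 | (5S,6E)-5-[(tert-butyldimethylsilyl)oxy]-7-methyl-3-methylidenenona-1,6-dien-8-yn-1-one (vinylketene) | O=C=CC(=C)C[C@H](O[Si](C)(C)C(C)(C)C)/C=C(\C)C#C | intermediate
12 | (1R,2S,5R,7R)-2-[(tert-butyldimethylsilyl)oxy]-7-ethynyl-7-methyl-4-methylidenebicyclo[3.1.1]heptan-6-one | O=C2[C@H]3[C@@H](O[Si](C)(C)C(C)(C)C)CC(=C)[C@@H]2[C@@]3(C)C#C | intermediate
13 | 6-(cyanomethylidene) derivative of 12 (E/Z mixture) | N#CC=C2[C@H]3[C@@H](O[Si](C)(C)C(C)(C)C)CC(=C)[C@@H]2[C@@]3(C)C#C | intermediate
14 | 6-(cyanomethyl) bicycle, 6-H syn to the C2–C4 bridge | N#CC[C@@H]2[C@H]3[C@@H](O[Si](C)(C)C(C)(C)C)CC(=C)[C@@H]2[C@@]3(C)C#C | intermediate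
15 | 6-(1-cyanoethyl) bicycle (both epimers at the nitrile α-carbon) | N#CC(C)[C@@H]2[C@H]3[C@@H](O[Si](C)(C)C(C)(C)C)CC(=C)[C@@H]2[C@@]3(C)C#C | intermediate
16 | 6-(2-cyanopropan-2-yl) bicycle | N#CC(C)(C)[C@@H]2[C@H]3[C@@H](O[Si](C)(C)C(C)(C)C)CC(=C)[C@@H]2[C@@]3(C)C#C | intermediate
17 | aldimine of 18 | N=CC(C)(C)[C@@H]2[C@H]3[C@@H](O[Si](C)(C)C(C)(C)C)CC(=C)[C@@H]2[C@@]3(C)C#C | intermediate
18 | 2-[2-[(tert-butyldimethylsilyl)oxy]-7-ethynyl-7-methyl-4-methylidenebicyclo[3.1.1]heptan-6-yl]-2-methylpropanal | O=CC(C)(C)[C@@H]2[C@H]3[C@@H](O[Si](C)(C)C(C)(C)C)CC(=C)[C@@H]2[C@@]3(C)C#C | intermediate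
19 | 7-acetyl analogue of 18 (keto aldehyde) | O=CC(C)(C)[C@@H]2[C@H]3[C@@H](O[Si](C)(C)C(C)(C)C)CC(=C)[C@@H]2[C@@]3(C)C(C)=O | intermediate
20 | tricyclic aldol (C3 OH, both epimers; C1 ketone) | O=C1CC(O)C(C)(C)[C@@H]2[C@H]3[C@@H](O[Si](C)(C)C(C)(C)C)CC(=C)[C@@H]2[C@]31C | intermediate
21 | tricyclic enone (C1 ketone, C2=C3, 7S OTBS, C9 methylidene) | O=C1C=CC(C)(C)[C@@H]2[C@H]3[C@@H](O[Si](C)(C)C(C)(C)C)CC(=C)[C@@H]2[C@]31C | intermediate
22 | C3 pinacol boronate of the C1 ketone | O=C1C[C@@H](B4OC(C)(C)C(C)(C)O4)C(C)(C)[C@@H]2[C@H]3[C@@H](O[Si](C)(C)C(C)(C)C)CC(=C)[C@@H]2[C@]31C | intermediate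
23 | tricyclic (3R)-hydroxy C1 ketone | O=C1C[C@@H](O)C(C)(C)[C@@H]2[C@H]3[C@@H](O[Si](C)(C)C(C)(C)C)CC(=C)[C@@H]2[C@]31C | intermediate
24 | (E)-2-methylbut-2-en-1-ol (tiglyl alcohol) | C/C=C(\C)CO | starting material
25 | (2R,3R)-2,3-epoxy-2-methylbutan-1-ol | OC[C@@]1(C)O[C@@H]1C | intermediate
26 | (2S,3R)-2,3-dimethyloxirane-2-carbaldehyde | O=C[C@@]1(C)O[C@@H]1C | intermediate
27 | tricyclic (1R)-alcohol, C3 (2S,3R)-2,3-dimethyloxirane-2-carboxylate, 7S OTBS | O[C@@H]1C[C@@H](OC(=O)[C@@]4(C)O[C@@H]4C)C(C)(C)[C@@H]2[C@H]3[C@@H](O[Si](C)(C)C(C)(C)C)CC(=C)[C@@H]2[C@]31C | intermediate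
28 | angelic acid ((Z)-2-methylbut-2-enoic acid) | C/C=C(/C)C(=O)O | starting material
29 | tricyclic C1 angelate, C3 epoxy ester, 7S OTBS | C/C=C(/C)C(=O)O[C@@H]1C[C@@H](OC(=O)[C@@]4(C)O[C@@H]4C)C(C)(C)[C@@H]2[C@H]3[C@@H](O[Si](C)(C)C(C)(C)C)CC(=C)[C@@H]2[C@]31C | intermediate
30 | tricyclic diester, 7S alcohol | C/C=C(/C)C(=O)O[C@@H]1C[C@@H](OC(=O)[C@@]4(C)O[C@@H]4C)C(C)(C)[C@@H]2[C@H]3[C@@H](O)CC(=C)[C@@H]2[C@]31C | intermediate
31 | tricyclic diester, C7 ketone, C9 methylidene | C/C=C(/C)C(=O)O[C@@H]1C[C@@H](OC(=O)[C@@]4(C)O[C@@H]4C)C(C)(C)[C@@H]2[C@H]3C(=O)CC(=C)[C@@H]2[C@]31C | intermediate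
32 | CNP0149458.1 | C/C=C(/C)C(=O)O[C@@H]1C[C@@H](OC(=O)[C@@]2(C)O[C@@H]2C)C(C)(C)[C@@H]2[C@H]3C(=O)C=C(C)[C@@H]2[C@]31C | target

**Totals**
Total step count: 17. Longest linear sequence: 14 (steps 1, 3–11, 14–17).

**Steps most likely to fail, with fallbacks**

Step 5 (ketene [2+2] onto an enyne). The alkene is less nucleophilic than a simple trisubstituted alkene, so ketene oligomerisation may win. The fallback sets out from acid 9. Ketene 11 is generated at room temperature in the presence of Ph3P=CHCN, so that a Wittig reaction on the ketene carbonyl gives the cyano vinylallene F1. Its allene, activated by EtAlCl2 at −78 °C (or heated in xylene), undergoes the analogous intramolecular allene–alkene [2+2] across the β,γ-bond, with the central carbon bonding to the less substituted alkene carbon. This gives alkylidene nitrile 13 directly, where the route is rejoined and step 6 is no longer needed.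

Step 7 (configuration at C5). If protonation does not occur cleanly from the face of the three-carbon bridge, C5 is instead set by ring constraint. The fallback sets out from ketone 12. Zn(OTf)2/Et3N-mediated addition of its alkyne to isobutyraldehyde gives the propargylic alcohol F2, and Ph3PAuNTf2-catalysed Meyer–Schuster rearrangement gives the (E)-enone F3. TBSOTf/Et3N converts this into the silyl dienol ether F4, whose γ-carbon can reach the cyclobutanone only from the C11 side. A BF3·OEt2-promoted intramolecular vinylogous Mukaiyama aldol closes the seven-membered ring to the tertiary hydroxy enone F5. Its xanthate F6 (KH, CS2, MeI) is reduced with Bu3SnH/AIBN, the bridged radical accepting hydrogen only from the outer face, and the route is rejoined at enone 21.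

Step 14 (Evans–Tishchenko with a hindered epoxy aldehyde; retro-aldol or acyl migration possible). The fallback sets out from hydroxy ketone 23. Aldehyde 26 is oxidised with NaClO2/NaH2PO4 to the epoxy acid F7, and Yamaguchi esterification of 23 with it gives the keto ester F8. Reagent-controlled reduction with (S)-Me-CBS oxazaborolidine/BH3·SMe2 (quaternary C11 side as the large group) then gives the 1R alcohol, and the route is rejoined at 27.

**Further compounds**
F1 | step 5 | (7S,8E)-7-[(tert-butyldimethylsilyl)oxy]-9-methyl-5-methylideneundeca-2,3,8-trien-10-ynenitrile | N#CC=C=CC(=C)C[C@H](O[Si](C)(C)C(C)(C)C)/C=C(\C)C#C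
F2 | step 7 | 7-(3-hydroxy-4-methylpent-1-yn-1-yl) analogue of 12 (both carbinol epimers) | O=C2[C@H]3[C@@H](O[Si](C)(C)C(C)(C)C)CC(=C)[C@@H]2[C@@]3(C)C#CC(O)C(C)C
F3 | step 7 | 7-[(E)-4-methylpent-2-enoyl] analogue of 12 | O=C2[C@H]3[C@@H](O[Si](C)(C)C(C)(C)C)CC(=C)[C@@H]2[C@@]3(C)C(=O)/C=C/C(C)C
F4 | step 7 | silyl dienol ether of F3 (1-silyloxy-4-methylpenta-1,3-dienyl at C7) | O=C2[C@H]3[C@@H](O[Si](C)(C)C(C)(C)C)CC(=C)[C@@H]2[C@@]3(C)C(O[Si](C)(C)C(C)(C)C)=CC=C(C)C
F5 | step 7 | 5-hydroxy derivative of enone 21 | O=C1C=CC(C)(C)[C@]2(O)[C@H]3[C@@H](O[Si](C)(C)C(C)(C)C)CC(=C)[C@@H]2[C@]31C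
F6 | step 7 | S-methyl xanthate of F5 | O=C1C=CC(C)(C)[C@]2(OC(=S)SC)[C@H]3[C@@H](O[Si](C)(C)C(C)(C)C)CC(=C)[C@@H]2[C@]31C
F7 | step 14 | (2S,3R)-2,3-dimethyloxirane-2-carboxylic acid | OC(=O)[C@@]1(C)O[C@@H]1C
F8 | step 14 | C3 epoxy ester of C1 ketone 23 | O=C1C[C@@H](OC(=O)[C@@]4(C)O[C@@H]4C)C(C)(C)[C@@H]2[C@H]3[C@@H](O[Si](C)(C)C(C)(C)C)CC(=C)[C@@H]2[C@]31C
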